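**Strategy.** Central-ring numbering: C1 (OMe), C2 (benzyl), C3 (OH), C4 (benzyl), C5 (arylethyl), C6 (benzyl). The segment C3, C2, C1, C6 shows the oxygen and carbon alternation of an α,γ-dibenzylated acetoacetate, so the ring is cut at C3–C4 and C5–C6. One thermal Diels–Alder reaction joins the double trimethylsilyl enol ether of that keto ester to an ynone bearing the aroyl group on one alkyne carbon and the arylethyl chain on the other. Methanol loss then delivers the hexasubstituted ring as an aroylresorcinol. The C4 carbonyl, the future third benzyl carbon, hydrogen-bonds to the C3 hydroxyl, leaving the C1 hydroxyl for methylation. Deoxygenation and hydrogenolysis finish.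

Key step: step 7

Remark on the chemistry: the target is achiral. The stereocentres in the keto esters and in the primary cycloadduct are transient and are drawn without configuration. Once the ketone is reduced, the carbon skeleton has a mirror plane through C2 and C5. Either monomethyl ether of the resorcinol therefore leads to the same target.

Step 1
Reactants: 1 methyl acetoacetate; 2 4-benzyloxybenzyl chloride
Product: 3 methyl 2-(4-benzyloxybenzyl)-3-oxobutanoate (racemic)
Conditions: 1 (2.5 equiv), K2CO3 (1.2 equiv), acetone, reflux; excess 1 removed in vacuo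
Reagents that add atoms: none
Why: Enolate C-alkylation (acetoacetic ester synthesis) in which the soft potassium enolate displaces the activated benzylic chloride, the excess of cheap, volatile 1 suppresses double alkylation, and the new C2 stereocentre is racemic and is erased in step 3.

Step 2
Reactants: 3 methyl 2-(4-benzyloxybenzyl)-3-oxobutanoate; 2 4-benzyloxybenzyl chloride
Product: 5 methyl 2-(4-benzyloxybenzyl)-5-(4-benzyloxyphenyl)-3-oxopentanoate (racemic), via sodium lithium dianion 4 (not isolated)
Conditions: NaH (1.1 equiv), THF, 0 °C; n-BuLi (1.05 equiv), 0 °C; 2 (1.0 equiv), 0 °C → rt; 1 M HCl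
Reagents that add atoms: none
Why: γ-Alkylation of a β-keto ester dianion, in which the more basic terminal carbanion takes the benzylic chloride while the stabilised, fully substituted α-enolate is too hindered to compete at this temperature.

Step 3
Reactants: 5 methyl 2-(4-benzyloxybenzyl)-5-(4-benzyloxyphenyl)-3-oxopentanoate
Product: 6 methyl 2-(4-benzyloxybenzyl)-5-(4-benzyloxyphenyl)-3-(trimethylsilyloxy)pent-2-enoate (E/Z mixture)
Conditions: Me3SiCl (1.8 equiv), Et3N (1.6 equiv), toluene, rt, argon; filtration, concentration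
Reagents that add atoms: chlorotrimethylsilane, C[Si](C)(C)Cl
Why: Soft enolisation and O-silylation of the β-keto ester gives the conjugated silyl enol ether, and its geometry does not matter because this double bond becomes the central single bond of the diene.

Step 4
Reactants: 6 methyl 2-(4-benzyloxybenzyl)-5-(4-benzyloxyphenyl)-3-(trimethylsilyloxy)pent-2-enoate
Product: 8 (1E,3Z)-2-(4-benzyloxybenzyl)-5-(4-benzyloxyphenyl)-1-methoxy-1,3-bis(trimethylsilyloxy)penta-1,3-diene, via lithium dienolate 7 (not isolated)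
Conditions: LiN(iPr)2 (commercial solution, 1.3 equiv), THF, −78 °C; Me3SiCl (1.5 equiv), −78 °C → rt; hexane, filtration under argon; used crude
Reagents that add atoms: chlorotrimethylsilane, C[Si](C)(C)Cl
Why: Kinetic γ-deprotonation of the β-silyloxy enoate and O-silylation of the extended ester dienolate (silyl ketene acetal formation) should give the 3Z geometry usual for 4-substituted dienes of this class, which puts the CH2Ar group on the outside of the s-cis diene, while the C1=C2 geometry is of no consequence.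

Step 5
Reactants: 9 1-(trimethylsilyl)propyne; 10 3-benzyloxybenzyl bromide
Product: 13 1-(benzyloxy)-3-(but-3-yn-1-yl)benzene, via lithiated silylpropyne 11 (not isolated), via silylated alkyne 12 (not isolated)
Conditions: 9 (1.2 equiv), n-BuLi (1.15 equiv), THF, −78 °C; 10, −78 °C → rt; then MeOH, K2CO3 (cat.), rt
Reagents that add atoms: none
Why: Propargylic lithiation and SN2 alkylation by the benzylic bromide, with the silyl group blocking the acetylenic terminus and disfavouring allene formation, followed by base-catalysed methanolysis of the alkynyl C–Si bond in the same flask.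

Step 6
Reactants: 13 1-(benzyloxy)-3-(but-3-yn-1-yl)benzene; 14 4-benzyloxybenzoyl chloride
Product: 15 1-(4-benzyloxyphenyl)-5-(3-benzyloxyphenyl)pent-2-yn-1-one
Conditions: PdCl2(PPh3)2 (2 mol %), CuI (4 mol %), Et3N (1.3 equiv), THF, rt
Reagents that add atoms: none
Why: Acyl Sonogashira coupling, in which zerovalent palladium inserts into the acyl C–Cl bond and the alkynyl group is passed on through copper, which avoids the double addition a lithium acetylide can undergo with an acid chloride.

Step 7
Reactants: 8 (1E,3Z)-2-(4-benzyloxybenzyl)-5-(4-benzyloxyphenyl)-1-methoxy-1,3-bis(trimethylsilyloxy)penta-1,3-diene; 15 1-(4-benzyloxyphenyl)-5-(3-benzyloxyphenyl)pent-2-yn-1-one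
Product: 18 4-(4-benzyloxybenzoyl)-2,6-bis(4-benzyloxybenzyl)-5-[2-(3-benzyloxyphenyl)ethyl]benzene-1,3-diol, via cyclohexadiene cycloadduct 16 (not isolated), via bis(trimethylsilyl) ether 17 (not isolated)
Conditions: 8 (2 equiv), toluene (about 2 M), sealed tube, argon, no Lewis acid, rt → 110 °C; then 1 M HCl, THF/MeOH, rt
Reagents that add atoms: none
Why: Normal-electron-demand Diels–Alder reaction: the HOMO of 8, raised by three oxygen donors, is largest at the silyl enol ether terminus (future C6), which engages the electrophilic β-carbon of 15 (future C5) ahead of the union of the ketene acetal carbon (future C3) with the α-carbon (future C4) in a single, strongly asynchronous [4+2] event. The central six-membered carbocycle is closed by this intermolecular cycloaddition (two σ-bonds in one operation), and even a fully stepwise Michael addition followed by a six-membered Claisen-type closure would give the same ring. Adduct 16 carries a mixed methyl silyl ketal carbon (C3) in a 1,4-relationship to the C6–H, so 1,4-elimination of methanol aromatises it to 17, and dilute acid then removes both silyl groups. The two sp3 centres of 16 form without control and vanish on aromatisation, so no stereocentre has to be set. The step needs regioselectivity (secured by the polarity match above), a reachable s-cis conformer (secured by the 3Z geometry that turns the C6 benzyl group outwards) and [4+2] rather than [3+3] closure (secured by the absence of a Lewis acid and by the C2 benzyl group, which denies an aldol-type closure at C2 any aromatic outcome). The closest known reaction type is the cycloaddition of 1-alkoxy-1,3-bis(silyloxy)butadienes with acetylenic ketones and esters, which gives resorcinols by loss of the alcohol.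

Step 8
Reactants: 18 4-(4-benzyloxybenzoyl)-2,6-bis(4-benzyloxybenzyl)-5-[2-(3-benzyloxyphenyl)ethyl]benzene-1,3-diol
Product: 19 (4-benzyloxyphenyl){3,5-bis(4-benzyloxybenzyl)-6-[2-(3-benzyloxyphenyl)ethyl]-2-hydroxy-4-methoxyphenyl}methanone
Conditions: MeI (1.1 equiv), K2CO3 (1.2 equiv), acetone, rt → 40 °C
Reagents that add atoms: iodomethane, CI
Why: Williamson ether synthesis under chelation control, in which the C3 hydroxyl is tied up in a hydrogen bond to the C4 ketone so that the C1 phenoxide is alkylated, and because of the latent C2/C5 mirror plane only over-methylation, not the site of methylation, could harm the route.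

Step 9
Reactants: 19 (4-benzyloxyphenyl){3,5-bis(4-benzyloxybenzyl)-6-[2-(3-benzyloxyphenyl)ethyl]-2-hydroxy-4-methoxyphenyl}methanone
Product: 22 2,4,6-tris(4-benzyloxybenzyl)-5-[2-(3-benzyloxyphenyl)ethyl]-3-methoxyphenol, via aryl ethyl carbonate 20 (not isolated), via ortho-quinone methide 21 (not isolated)
Conditions: ClCO2Et (1.3 equiv), Et3N (1.4 equiv), THF, 0 °C; filtration; NaBH4 (4 equiv), H2O/THF, 0 °C → rt
Reagents that add atoms: none
Why: Ortho-hydroxyl-assisted deoxygenation of an aryl ketone, in which borohydride reduces the ketone of 20, the carbonate migrates to the benzylic alkoxide and is expelled by the phenoxide, and quinone methide 21 accepts a second hydride, all in a non-acidic medium that spares the benzyl ethers and avoids a benzhydryl cation able to close a seven-membered ring onto the neighbouring arylethyl arene.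

Step 10
Reactants: 22 2,4,6-tris(4-benzyloxybenzyl)-5-[2-(3-benzyloxyphenyl)ethyl]-3-methoxyphenol
Product: 23 2,4,6-tris(4-hydroxybenzyl)-5-[2-(3-hydroxyphenyl)ethyl]-3-methoxyphenol (CNP0262401.0)
Conditions: H2 (1 atm), Pd/C (10 wt %), EtOAc/MeOH, rt
Reagents that add atoms: none
Why: Catalytic hydrogenolysis cleaves the four benzyl aryl ethers, while the aryl methyl ether, the diarylmethane C–C bonds and the phenols are inert under these conditions.

**Compound list**
1 | methyl acetoacetate | COC(=O)CC(C)=O | starting material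
2 | 4-benzyloxybenzyl chloride | ClCc1ccc(OCc2ccccc2)cc1 | starting material
3 | methyl 2-(4-benzyloxybenzyl)-3-oxobutanoate (racemic) | COC(=O)C(Cc1ccc(OCc2ccccc2)cc1)C(C)=O | intermediate
4 | sodium lithium dianion (bis-enolate) of 3 | [Na+].[Li+].COC([O-])=C(Cc1ccc(OCc2ccccc2)cc1)C([O-])=C | intermediate
5 | methyl 2-(4-benzyloxybenzyl)-5-(4-benzyloxyphenyl)-3-oxopentanoate (racemic) | COC(=O)C(Cc1ccc(OCc2ccccc2)cc1)C(=O)CCc1ccc(OCc2ccccc2)cc1 | intermediate
6 | methyl 2-(4-benzyloxybenzyl)-5-(4-benzyloxyphenyl)-3-(trimethylsilyloxy)pent-2-enoate (E/Z mixture) | COC(=O)C(Cc1ccc(OCc2ccccc2)cc1)=C(O[Si](C)(C)C)CCc1ccc(OCc2ccccc2)cc1 | intermediate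
7 | lithium dienolate of 6 | [Li+].CO/C([O-])=C(Cc1ccc(OCc2ccccc2)cc1)\C(O[Si](C)(C)C)=C\Cc1ccc(OCc2ccccc2)cc1 | intermediate
8 | (1E,3Z)-2-(4-benzyloxybenzyl)-5-(4-benzyloxyphenyl)-1-methoxy-1,3-bis(trimethylsilyloxy)penta-1,3-diene | CO/C(O[Si](C)(C)C)=C(Cc1ccc(OCc2ccccc2)cc1)\C(O[Si](C)(C)C)=C\Cc1ccc(OCc2ccccc2)cc1 | intermediate
9 | 1-(trimethylsilyl)propyne | CC#C[Si](C)(C)C | starting material
10 | 3-benzyloxybenzyl bromide | BrCc1cccc(OCc2ccccc2)c1 | starting material
11 | 3-lithio-1-(trimethylsilyl)propyne | [Li]CC#C[Si](C)(C)C | intermediate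
12 | [4-(3-benzyloxyphenyl)but-1-yn-1-yl]trimethylsilane | C[Si](C)(C)C#CCCc1cccc(OCc2ccccc2)c1 | intermediate
13 | 1-(benzyloxy)-3-(but-3-yn-1-yl)benzene | C#CCCc1cccc(OCc2ccccc2)c1 | intermediate
14 | 4-benzyloxybenzoyl chloride | O=C(Cl)c1ccc(OCc2ccccc2)cc1 | starting material
15 | 1-(4-benzyloxyphenyl)-5-(3-benzyloxyphenyl)pent-2-yn-1-one | O=C(C#CCCc1cccc(OCc2ccccc2)c1)c1ccc(OCc2ccccc2)cc1 | intermediate
16 | (4-benzyloxyphenyl){3,5-bis(4-benzyloxybenzyl)-2-[2-(3-benzyloxyphenyl)ethyl]-6-methoxy-4,6-bis(trimethylsilyloxy)cyclohexa-1,4-dien-1-yl}methanone (diastereomer mixture) | COC1(O[Si](C)(C)C)C(Cc2ccc(OCc3ccccc3)cc2)=C(O[Si](C)(C)C)C(Cc2ccc(OCc3ccccc3)cc2)C(CCc2cccc(OCc3ccccc3)c2)=C1C(=O)c1ccc(OCc2ccccc2)cc1 | intermediate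
17 | 4-(4-benzyloxybenzoyl)-2,6-bis(4-benzyloxybenzyl)-5-[2-(3-benzyloxyphenyl)ethyl]-1,3-bis(trimethylsilyloxy)benzene | C[Si](C)(C)Oc1c(Cc2ccc(OCc3ccccc3)cc2)c(O[Si](C)(C)C)c(C(=O)c2ccc(OCc3ccccc3)cc2)c(CCc2cccc(OCc3ccccc3)c2)c1Cc1ccc(OCc2ccccc2)cc1 | intermediate
18 | 4-(4-benzyloxybenzoyl)-2,6-bis(4-benzyloxybenzyl)-5-[2-(3-benzyloxyphenyl)ethyl]benzene-1,3-diol | Oc1c(Cc2ccc(OCc3ccccc3)cc2)c(O)c(C(=O)c2ccc(OCc3ccccc3)cc2)c(CCc2cccc(OCc3ccccc3)c2)c1Cc1ccc(OCc2ccccc2)cc1 | intermediate
19 | (4-benzyloxyphenyl){3,5-bis(4-benzyloxybenzyl)-6-[2-(3-benzyloxyphenyl)ethyl]-2-hydroxy-4-methoxyphenyl}methanone | COc1c(Cc2ccc(OCc3ccccc3)cc2)c(O)c(C(=O)c2ccc(OCc3ccccc3)cc2)c(CCc2cccc(OCc3ccccc3)c2)c1Cc1ccc(OCc2ccccc2)cc1 | intermediate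
20 | ethyl carbonate of the C3 phenol of 19 | COc1c(Cc2ccc(OCc3ccccc3)cc2)c(OC(=O)OCC)c(C(=O)c2ccc(OCc3ccccc3)cc2)c(CCc2cccc(OCc3ccccc3)c2)c1Cc1ccc(OCc2ccccc2)cc1 | intermediate
21 | ortho-quinone methide (C3 carbonyl, exocyclic C4=CHAr, geometry undefined) | COC1=C(Cc2ccc(OCc3ccccc3)cc2)C(=O)C(=Cc2ccc(OCc3ccccc3)cc2)C(CCc2cccc(OCc3ccccc3)c2)=C1Cc1ccc(OCc2ccccc2)cc1 | intermediate
22 | 2,4,6-tris(4-benzyloxybenzyl)-5-[2-(3-benzyloxyphenyl)ethyl]-3-methoxyphenol | COc1c(Cc2ccc(OCc3ccccc3)cc2)c(O)c(Cc2ccc(OCc3ccccc3)cc2)c(CCc2cccc(OCc3ccccc3)c2)c1Cc1ccc(OCc2ccccc2)cc1 | intermediate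
23 | 2,4,6-tris(4-hydroxybenzyl)-5-[2-(3-hydroxyphenyl)ethyl]-3-methoxyphenol | COc1c(Cc2ccc(O)cc2)c(O)c(Cc2ccc(O)cc2)c(CCc2cccc(O)c2)c1Cc1ccc(O)cc1 | target

**Total step count:** 10. **Longest linear sequence:** 8 (steps 1–4, then 7–10). The ynone branch (steps 5 and 6) is convergent.

**Steps most likely to fail**

1. Step 7. Bond formation between the substituted diene terminus and the alkyl-bearing alkyne carbon of a donor-deactivated ynone may be too slow. Thermal silyl migration and hydrolysis of the diene could then outrun the cycloaddition.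
   - The fallback sets out from 13 and again uses 8. It moves the aryl group to a later C–C bond formation so that a smaller, more electrophilic dienophile can be used.
   - Deprotonation of 13 with n-BuLi and formylation with DMF (inverse quench into aqueous KH2PO4) should give 5-(3-benzyloxyphenyl)pent-2-ynal F1.
   - Cycloaddition of F1 with 8 in toluene and acidic work-up should give 3,5-bis(4-benzyloxybenzyl)-6-[2-(3-benzyloxyphenyl)ethyl]-2,4-dihydroxybenzaldehyde F2.
   - Chelation-controlled methylation (MeI, K2CO3, acetone) should give 3,5-bis(4-benzyloxybenzyl)-6-[2-(3-benzyloxyphenyl)ethyl]-2-hydroxy-4-methoxybenzaldehyde F3.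
   - Grignard addition of excess 4-benzyloxyphenylmagnesium bromide should give racemic 2,4-bis(4-benzyloxybenzyl)-6-[(4-benzyloxyphenyl)(hydroxy)methyl]-5-[2-(3-benzyloxyphenyl)ethyl]-3-methoxyphenol F4.
   - Hydrogenolysis over Pd/C removes the benzhydrylic hydroxyl together with the four benzyl ethers, and the route is rejoined at 23.

2. Step 4. Attack of the amide base at silicon, incomplete γ-deprotonation of the hindered enoate and hydrolysis during isolation may erode the diene.
   - The fallback sets out from 5 and installs the C1 methyl ether before the ring is built.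
   - Trimethyl orthoformate with catalytic H2SO4 in MeOH should give methyl 2-(4-benzyloxybenzyl)-5-(4-benzyloxyphenyl)-3-methoxypent-2-enoate F5. This compound can be purified and offers the base no silicon to attack.
   - LiN(iPr)2 followed by Me3SiCl should give (1E,3Z)-2-(4-benzyloxybenzyl)-5-(4-benzyloxyphenyl)-1,3-dimethoxy-1-(trimethylsilyloxy)penta-1,3-diene F6.
   - Cycloaddition of F6 with 15, methanol loss and acidic desilylation lead directly to 19, so step 8 is no longer needed.

3. Step 9. Slow acylation of the hindered, hydrogen-bonded phenol and slow hydride delivery to the twisted diaryl ketone may let hydrolysis of the carbonate win.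
   - The fallback sets out from 19 and switches from the anionic quinone methide manifold to a cationic one that needs no derivatisation of the phenol.
   - Ionic hydrogenation with a large excess of Et3SiH and CF3CO2H in CH2Cl2 (0 °C → rt) reduces the protonated ketone and then the doubly donor-stabilised benzhydryl cation, and the route is rejoined at 22.
   - The excess silane should intercept the cation ahead of Friedel–Crafts closure onto the arylethyl ring.
   - Partial loss of benzyl ethers does no harm, because step 10 removes them all.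
   - No new compound is made.

**Further compounds**
F1 | step 7 | 5-(3-benzyloxyphenyl)pent-2-ynal | O=CC#CCCc1cccc(OCc2ccccc2)c1
F2 | step 7 | 3,5-bis(4-benzyloxybenzyl)-6-[2-(3-benzyloxyphenyl)ethyl]-2,4-dihydroxybenzaldehyde | Oc1c(Cc2ccc(OCc3ccccc3)cc2)c(O)c(C=O)c(CCc2cccc(OCc3ccccc3)c2)c1Cc1ccc(OCc2ccccc2)cc1
F3 | step 7 | 3,5-bis(4-benzyloxybenzyl)-6-[2-(3-benzyloxyphenyl)ethyl]-2-hydroxy-4-methoxybenzaldehyde | COc1c(Cc2ccc(OCc3ccccc3)cc2)c(O)c(C=O)c(CCc2cccc(OCc3ccccc3)c2)c1Cc1ccc(OCc2ccccc2)cc1
F4 | step 7 | 2,4-bis(4-benzyloxybenzyl)-6-[(4-benzyloxyphenyl)(hydroxy)methyl]-5-[2-(3-benzyloxyphenyl)ethyl]-3-methoxyphenol (racemic) | COc1c(Cc2ccc(OCc3ccccc3)cc2)c(O)c(C(O)c2ccc(OCc3ccccc3)cc2)c(CCc2cccc(OCc3ccccc3)c2)c1Cc1ccc(OCc2ccccc2)cc1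
F5 | step 4 | methyl 2-(4-benzyloxybenzyl)-5-(4-benzyloxyphenyl)-3-methoxypent-2-enoate | COC(=O)C(Cc1ccc(OCc2ccccc2)cc1)=C(OC)CCc1ccc(OCc2ccccc2)cc1
F6 | step 4 | (1E,3Z)-2-(4-benzyloxybenzyl)-5-(4-benzyloxyphenyl)-1,3-dimethoxy-1-(trimethylsilyloxy)penta-1,3-diene | CO/C(O[Si](C)(C)C)=C(Cc1ccc(OCc2ccccc2)cc1)\C(OC)=C\Cc1ccc(OCc2ccccc2)cc1
F0 | step 9 | none | none
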